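# Proposed synthesis of CNP0233409.1 by cyclobutenone–siloxyalkyne benzannulation

## The problem

The target (27) is a 2,3-dimethylchroman-4-one whose benzene ring carries a substituent on every carbon. These are ring oxygen O1 on C8a, the C4 ketone on C4a, a free chelated hydroxyl on C5, the hexanoic acid chain (through benzylic C3') on C6, a methyl ether on C7 and a prenyl group on C8. The three oxygens are in three different states and the carbon substituents sit between them, so stepwise substitution of a symmetrical trioxygenated benzene would have to distinguish positions and oxygens that differ only slightly. There are three stereocentres. C3' (R) is insulated from ring C by the arene and needs its own source of asymmetry. C2 (S) also needs an external source. C3 (S) lies α to the ketone and can be left to C2, because the trans-2,3-dimethyl arrangement is the more stable one. The sensitive groups are the prenyl alkene (acid-induced cyclisation onto a neighbouring hydroxyl), the chromanone (β-elimination of the O1 phenoxide from the enolate would open the ring and erase C2) and the C5 hydroxyl/carboxylic acid pair, which can close to a dihydrocoumarin. That last liability is used here as a traceless way to tell the C5 oxygen from the C8a oxygen. The key step rests on the alternation round the ring of oxygen-bearing carbons (C5, C7, C8a) and carbon-bearing ones (C6, C8, C4a). This is the polarity pattern that results when a ketene carbon (C5), a vinylogous ester unit (C6–C7–C8) and an ynol ether (C8a–C4a) are joined.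

## Retrosynthesis

**27 from lactone 26.** The free acid and the free C5 hydroxyl are joined retrosynthetically as an aryl lactone. No skeletal bond is cut. The gain is that one small ring protects both groups through the endgame and is opened by hydroxide far more easily than a methyl ester would be, which matters because ring C is base-sensitive. The forward step must be fast and cold.

**26 from aldehyde 24 (C3–C4).** Ring C is opened between C3 and C4. Cutting C4–C4a instead would mean a Friedel–Crafts acylation with a Lewis acid beside the prenyl group. Cutting O1–C2 after an aldol would require a ketone, a chiral enolate and more steps. The C3–C4 cut needs only an aldehyde and an O-butenyl ether, which are joined by carbene-catalysed hydroacylation without acid. The forward reaction must form the bond at the internal alkene carbon and leave C3 trans to C2.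

**24 from phenol 22 and (R)-but-3-en-2-ol 23 (O1–C2).** The ether bond is cut so that C2 comes from a commercial alcohol by Mitsunobu inversion. The precursor 22 has a single free hydroxyl, so no regiochemical question remains.

**22 back to phenol 18 (C4a–C4, functional-group changes).** Desilylation (22 from 21), lactonisation (21 from 20) and ortho-formylation (20 from 18) are removed in turn. Formylation is placed first because it liberates methoxide, which a lactone would not survive. Lactonisation precedes desilylation so that acid never meets a prenyl group with a free ortho hydroxyl. Compound 18 has only one free aromatic position, C4a.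

**18 from cyclobutenone 9 and siloxyalkyne 13 (C4a–C5, C8–C8a, C5–C6).** The arene is taken apart into a four-carbon and a two-carbon piece. Against any substitution sequence, this cut places every substituent through the component that carries it. The cyclobutenone carbonyl carbon becomes C5 (free OH), its sp3 carbon C6 (chain), its methoxy carbon C7 and its prenyl carbon C8. The alkyne supplies C8a (OTIPS) and C4a (H). The forward reaction must deliver the right regiochemistry and must not disturb C3'.

**9 from hemiester 2 and ynol ether 6.** The cyclobutenone is cut across its C5–C8 and C6–C7 bonds into aldoketene 8 (from 2 through acid chloride 7) and 1-methoxy-5-methylhex-4-en-1-yne 6. The methyl ynol ether provides the C7 methyl ether directly and cannot fragment by a retro-ene path. Siloxyalkyne 13 comes from acetylene 10 by ynolate silylation.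

**2 from anhydride 1; 6 from 3 and 4.** Hemiester 2 is the desymmetrisation product of prochiral 3-propylglutaric anhydride 1. Its acid arm becomes the ketene (later C5 and C6) and its ester arm becomes the target's carboxylic acid. Ynol ether 6 comes from chloroacetaldehyde dimethyl acetal 3 and prenyl bromide 4.

## Roads not taken

**Alternative 1:** The cut runs through C8a–O1 and C4a–C4 together. The aryne across C4a–C8a, released from silyl triflate A1 with CsF, takes up the chiral acid A2. The carboxylate oxygen adds at C8a and the aryl anion captures the acyl carbon, giving hydroxy ketone A3. PMB removal, Mitsunobu closure of O1 onto C2 with inversion and lactone opening would finish.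
- Merits: this is the most convergent entry to ring C. Both C2 and C3 arrive ready-made, closure by inversion is a dependable route to the trans isomer, and no formylation or carbene step is needed. In the security of C2 and C3 it is better than the chosen plan, which leaves C3 to equilibration.
- Weak points: regiochemistry depends only on the inductive pull of the C5 lactone oxygen. The aryne sits beside a trisubstituted alkene with allylic hydrogens, which invites ene reactions. Such insertions usually need excess aryne, and the phenol of A3 is itself an aryne trap. The C3–H of A3 lies between a ketone and a β-alkoxy group, so fluoride can epimerise it or trigger β-elimination of the PMB ether. The plan also says nothing about how the pentasubstituted ring of A1 is assembled.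
- Comparison: the chosen plan offers a regiodefined construction of the arene and fluoride-free ring-C chemistry in return.

**Alternative 2:** The cut is C3–C4 alone. Aldehyde A4 (identical with 24) is closed by a triazolium-derived carbene and DBU to tricyclic lactone A5 (identical with 26).
- Merits: the closure needs no Lewis acid near the prenyl group, C2 comes from a purchasable alcohol and C3 is set by equilibration. The chosen plan adopts it unchanged as step 10, so from A4 onward the two plans are equally good.
- Weak points: the aldehyde is hindered on both ortho sides, base is present beside C2, and an aryl lactone is exposed to carbene and DBU. The chosen plan shares all of these. What this alternative leaves open is the origin of A4. By substitution chemistry it would require methylating one of three oxygens, prenylating one of two like carbons and introducing the C3' chain asymmetrically at the other.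
- Comparison: the chosen plan's advantage is the benzannulation, which removes those selectivity problems.

**Alternative 3:** The cut removes both methyl groups. Chromone A6 takes up methyl from MeMgBr at C2 under CuBr·SMe2 (monovalent copper) and a chiral diphosphine. The magnesium enolate is then methylated by MeI anti to the new C2 methyl, giving chromanone A7. MOM removal and ester hydrolysis follow.
- Merits: both ring-C centres come from one catalytic operation. No stoichiometric chiral reagent or Mitsunobu reaction is needed, and trans selectivity is kinetic. In economy of stereocontrol it is better than the chosen endgame.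
- Weak points: A6 carries a methyl ester exposed to a Grignard reagent, while the chromone is deactivated by three donor oxygens and shielded by the peri MOM ether. Methyl is the least willing group to transfer in such additions. The enolate must be warmed to react with MeI, which is where O1 phenoxide elimination and double methylation set in. The final deprotections (acid beside prenyl, prolonged hydroxide on the chromanone) are harsher than a lactone opening. A C4a acetyl group and the hexasubstituted arene are still presupposed.
- Comparison: the chosen plan offers milder reagents around the ester and prenyl group and a one-step unveiling in return.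

Key step: step 5

Assumption: the quinidine-derived catalyst (DHQD)2AQN is taken to deliver the (S)-hemiester 2; should it favour the mirror image, the quinine-derived pseudo-enantiomer (DHQ)2AQN is used and nothing else changes.

## Route

Step 1
Reactants: 1 3-propylglutaric anhydride
Product: 2 (3S)-3-(2-methoxy-2-oxoethyl)hexanoic acid
Conditions: MeOH (10 equiv), hydroquinidine anthraquinone-1,4-diyl diether [(DHQD)2AQN] (20 mol%), Et2O, −40 °C
Reagents that add atoms: methanol, CO
Why: Alkaloid-catalysed desymmetrising alcoholysis of a prochiral anhydride; the quinuclidine nitrogen activates methanol as a general base and the chiral pocket directs it to one enantiotopic carbonyl, which sets C3' of the target (S here, R later only because the priorities of the two arms change).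

Step 2
Reactants: 3 chloroacetaldehyde dimethyl acetal; 4 prenyl bromide
Product: 6 1-methoxy-5-methylhex-4-en-1-yne, via lithium methoxyacetylide 5 (not isolated)
Conditions: Et2NH, n-BuLi (3 equiv each), THF, 0 °C; 3, 0 °C → rt; then DMPU, 4, −78 °C → rt
Reagents that add atoms: none
Why: Threefold base treatment of the chloroacetal (loss of methanol and HCl, then deprotonation) is the standard entry to alkoxyacetylides, and the acetylide is alkylated by SN2 at the primary allylic carbon.

Step 3
Reactants: 2 (3S)-3-(2-methoxy-2-oxoethyl)hexanoic acid; 6 1-methoxy-5-methylhex-4-en-1-yne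
Product: 9 methyl (3R)-3-[2-methoxy-3-(3-methylbut-2-enyl)-4-oxocyclobut-2-en-1-yl]hexanoate, via acid chloride 7 (not isolated), via aldoketene 8 (not isolated)
Conditions: (COCl)2, DMF (cat.), CH2Cl2, 0 °C → rt, concentrate; then added over 4 h to 6 (1.5 equiv), Et3N, Et2O, 35 °C
Reagents that add atoms: none
Why: Dehydrochlorination of the acid chloride gives the aldoketene, which undergoes [2+2] cycloaddition with the ynol ether; the ketene carbonyl carbon bonds to the nucleophilic prenyl-bearing alkyne carbon, so methoxy lands on the future C7 and prenyl on the future C8. The new ring stereocentre forms unselectively and is destroyed in step 5, and C3' is β to the reacting carbonyl and untouched.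

Step 4
Reactants: 10 acetylene
Product: 13 (triisopropylsilyloxy)ethyne, via lithium acetylide 11 (not isolated), via lithium ethynolate 12 (not isolated)
Conditions: n-BuLi, THF, −78 °C; transfer to t-BuOOLi (from t-BuOOH, LiHMDS), THF, −78 → −20 °C; then TIPSOTf, −78 → 0 °C
Reagents that add atoms: tert-butyl hydroperoxide, CC(C)(C)OO; triisopropylsilyl trifluoromethanesulfonate, CC(C)[Si](C(C)C)(C(C)C)OS(=O)(=O)C(F)(F)F
Why: Electrophilic oxygenation of a lithium acetylide by lithium tert-butyl peroxide gives the ynolate and the bulky silyl triflate traps it on oxygen; this is the general route from terminal alkynes to siloxyalkynes, applied here to acetylene itself and run cold so that the monolithium acetylide is oxidised before it can disproportionate.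

Step 5
Reactants: 9 methyl (3R)-3-[2-methoxy-3-(3-methylbut-2-enyl)-4-oxocyclobut-2-en-1-yl]hexanoate; 13 (triisopropylsilyloxy)ethyne
Product: 18 methyl (3R)-3-[2-hydroxy-6-methoxy-5-(3-methylbut-2-enyl)-4-(triisopropylsilyloxy)phenyl]hexanoate, via vinylketene 14 (not isolated), via 4-vinylcyclobutenone 15 (not isolated), via dienylketene 16 (not isolated), via cyclohexadienone 17 (not isolated)
Conditions: 13 (2 equiv), toluene (degassed), 80 °C then 110 °C, sealed tube
Reagents that add atoms: none
Why: This is a Danheiser benzannulation of a cyclobutenone with a siloxyalkyne, a pericyclic cascade. Heat opens 9 by conrotatory 4π electrocyclic ring opening to vinylketene 14, whose ketene carbon is the future C5. The electron-rich CH terminus of 13 attacks that carbon and the silyloxy-bearing carbon bonds to the prenyl-bearing ketene carbon, a [2+2] cycloaddition that gives 15 with the new C4a–C5 and C8–C8a bonds. Compound 15 opens in a second 4π step to dienylketene 16, which closes the only new ring, the arene, by thermal disrotatory 6π electrocyclisation between C5 and C6 to give 17, and tautomerisation of the C6–H delivers phenol 18. No stereocentre is created, since the ring carbon of 9, the quaternary carbon of 15 and C6 of 17 all end up sp2, so either epimer of 9 serves, and C3' lies outside the reacting π system, has no acidic hydrogen and passes through unchanged. The selectivity needed is regiochemical and polarity secures it: the ketene carbonyl carbon is the electrophile and the carbon β to oxygen of the ynol ether the nucleophile, which puts OTIPS on C8a and H on C4a, while the prenyl alkene is far less nucleophilic and cannot reach the ketene without strain. The 3-methoxy group makes 9 a vinylogous ester and a less willing ring opener than the usual 3-alkylcyclobutenones, hence the stepwise rise in temperature and the excess of 13.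

Step 6
Reactants: 18 methyl (3R)-3-[2-hydroxy-6-methoxy-5-(3-methylbut-2-enyl)-4-(triisopropylsilyloxy)phenyl]hexanoate
Product: 20 methyl (3R)-3-[3-formyl-2-hydroxy-6-methoxy-5-(3-methylbut-2-enyl)-4-(triisopropylsilyloxy)phenyl]hexanoate, via hydroxymethylphenol 19 (not isolated)
Conditions: MgCl2, Et3N, (CH2O)n, MeCN, 80 °C
Reagents that add atoms: paraformaldehyde (formaldehyde), C=O
Why: Casnati–Skattebøl ortho-formylation; the magnesium phenoxide of the C5 hydroxyl delivers formaldehyde to its only free ortho carbon, C4a, and the hydroxymethylphenol is oxidised in situ by a second formaldehyde through hydride transfer. The medium is mildly basic and free of Lewis or protic acid, so ester, silyl ether and prenyl survive, and any 18 that lactonised in step 5 is reopened by the methoxide formed and converges on 20.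

Step 7
Reactants: 20 methyl (3R)-3-[3-formyl-2-hydroxy-6-methoxy-5-(3-methylbut-2-enyl)-4-(triisopropylsilyloxy)phenyl]hexanoate
Product: 21 (4R)-5-methoxy-6-(3-methylbut-2-enyl)-2-oxo-4-propyl-7-(triisopropylsilyloxy)chromane-8-carbaldehyde
Conditions: TsOH·H2O (5 mol%), toluene, 80 °C, 5 Å molecular sieves
Reagents that add atoms: none
Why: Acid-catalysed lactonisation (intramolecular transesterification) of the C5 hydroxyl onto the methyl ester closes a six-membered aryl lactone, driven by uptake of MeOH on the sieves, and ties up the C5 oxygen and the carboxyl together. The prenyl group has only an ether and a silyl ether as neighbours at this stage, so acid-induced chroman formation has no free hydroxyl to use.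

Step 8
Reactants: 21 (4R)-5-methoxy-6-(3-methylbut-2-enyl)-2-oxo-4-propyl-7-(triisopropylsilyloxy)chromane-8-carbaldehyde
Product: 22 (4R)-7-hydroxy-5-methoxy-6-(3-methylbut-2-enyl)-2-oxo-4-propylchromane-8-carbaldehyde
Conditions: TBAF, AcOH (1:1), THF, 0 °C
Reagents that add atoms: none
Why: Fluoride cleavage of an aryl silyl ether, eased by the ortho formyl group; acetic acid buffering keeps the medium from opening the aryl lactone, and the C8a hydroxyl emerges as the only hydroxyl in the molecule.

Step 9
Reactants: 22 (4R)-7-hydroxy-5-methoxy-6-(3-methylbut-2-enyl)-2-oxo-4-propylchromane-8-carbaldehyde; 23 (R)-but-3-en-2-ol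
Product: 24 (4R)-7-[(2S)-but-3-en-2-yloxy]-5-methoxy-6-(3-methylbut-2-enyl)-2-oxo-4-propylchromane-8-carbaldehyde
Conditions: PPh3, DIAD, THF, 0 °C → rt
Reagents that add atoms: none
Why: Mitsunobu etherification; the acidic formyl-activated phenol displaces the oxyphosphonium derivative of the secondary allylic alcohol by SN2 with inversion, so the (R)-alcohol gives the (S)-ether and sets C2 of the target.

Step 10
Reactants: 24 (4R)-7-[(2S)-but-3-en-2-yloxy]-5-methoxy-6-(3-methylbut-2-enyl)-2-oxo-4-propylchromane-8-carbaldehyde
Product: 26 lactone of (3R)-3-[(2S,3S)-5-hydroxy-7-methoxy-2,3-dimethyl-8-(3-methylbut-2-enyl)-4-oxochroman-6-yl]hexanoic acid onto its C5 hydroxyl, via cis-chromanone 25 (not isolated)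
Conditions: 2-mesityl-6,7-dihydro-5H-pyrrolo[2,1-c][1,2,4]triazol-2-ium chloride (20 mol%), DBU (40 mol%), 1,4-dioxane, 80 °C
Reagents that add atoms: none
Why: Carbene-catalysed intramolecular hydroacylation of an unactivated alkene (Stetter-type umpolung without a Michael acceptor); the triazolylidene turns the aldehyde into a hydroxy-enamine acyl anion equivalent that adds to the internal alkene carbon while its OH proton passes to the terminus in a concerted ene-like step, forming C3–C4 by 6-exo closure and turning the CH2 terminus into the C3 methyl. C2 is fixed by the ether; C3 forms under its influence and, being α to the new ketone, equilibrates under DBU from any cis isomer 25 to the more stable trans (2S,3S) arrangement with both methyls pseudo-equatorial.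

Step 11
Reactants: 26 lactone of (3R)-3-[(2S,3S)-5-hydroxy-7-methoxy-2,3-dimethyl-8-(3-methylbut-2-enyl)-4-oxochroman-6-yl]hexanoic acid onto its C5 hydroxyl
Product: 27 (3R)-3-[(2S,3S)-5-hydroxy-7-methoxy-2,3-dimethyl-8-(3-methylbut-2-enyl)-4-oxochroman-6-yl]hexanoic acid
Conditions: LiOH (3 equiv), THF/H2O (3:1), 0 °C; then cold 0.5 M HCl to pH 3
Reagents that add atoms: lithium hydroxide (aqueous), [Li+].[OH-]
Why: Saponification of an aryl ester; hydroxide opens the lactone within minutes at 0 °C, far faster than enolisation and β-elimination in ring C, and the released C5 phenoxide is conjugated with and then hydrogen-bonded to the C4 carbonyl, so it does not relactonise on cold acidification. No stereocentre is touched, since C3' is not enolisable and C3 is already in its stable configuration.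

## Compound list

1 | 3-propylglutaric anhydride (4-propyloxane-2,6-dione) | CCCC1CC(=O)OC(=O)C1 | starting material
2 | (3S)-3-(2-methoxy-2-oxoethyl)hexanoic acid | CCC[C@H](CC(=O)OC)CC(=O)O | intermediate
3 | chloroacetaldehyde dimethyl acetal | COC(CCl)OC | starting material
4 | prenyl bromide (1-bromo-3-methylbut-2-ene) | CC(C)=CCBr | starting material
5 | lithium methoxyacetylide | [Li]C#COC | intermediate
6 | 1-methoxy-5-methylhex-4-en-1-yne | COC#CCC=C(C)C | intermediate
7 | methyl (3R)-3-(2-chloro-2-oxoethyl)hexanoate | CCC[C@H](CC(=O)OC)CC(=O)Cl | intermediate
8 | methyl (3R)-3-(2-oxoethenyl)hexanoate (aldoketene) | CCC[C@H](CC(=O)OC)C=C=O | intermediate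
9 | methyl (3R)-3-[2-methoxy-3-(3-methylbut-2-enyl)-4-oxocyclobut-2-en-1-yl]hexanoate, both epimers at the ring carbon | CCC[C@H](CC(=O)OC)C1C(=O)C(CC=C(C)C)=C1OC | intermediate
10 | acetylene | C#C | starting material
11 | lithium acetylide | [Li]C#C | intermediate
12 | lithium ethynolate | [Li]OC#C | intermediate
13 | (triisopropylsilyloxy)ethyne | C#CO[Si](C(C)C)(C(C)C)C(C)C | intermediate
14 | methyl (3R)-3-[2-methoxy-3-(3-methylbut-2-enyl)-4-oxobuta-1,3-dienyl]hexanoate (vinylketene, alkene geometry not fixed) | CCC[C@H](CC(=O)OC)C=C(OC)C(CC=C(C)C)=C=O | intermediate
15 | methyl (3R)-3-{2-methoxy-2-[1-(3-methylbut-2-enyl)-4-oxo-2-(triisopropylsilyloxy)cyclobut-2-en-1-yl]ethenyl}hexanoate, both configurations at the quaternary ring carbon | CCC[C@H](CC(=O)OC)C=C(OC)C1(CC=C(C)C)C(=O)C=C1O[Si](C(C)C)(C(C)C)C(C)C | intermediate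
16 | methyl (3R)-3-[2-methoxy-3-(3-methylbut-2-enyl)-6-oxo-4-(triisopropylsilyloxy)hexa-1,3,5-trienyl]hexanoate (dienylketene) | CCC[C@H](CC(=O)OC)C=C(OC)C(CC=C(C)C)=C(O[Si](C(C)C)(C(C)C)C(C)C)C=C=O | intermediate
17 | methyl (3R)-3-[2-methoxy-3-(3-methylbut-2-enyl)-6-oxo-4-(triisopropylsilyloxy)cyclohexa-2,4-dien-1-yl]hexanoate, both epimers at the ring sp3 carbon | CCC[C@H](CC(=O)OC)C1C(=O)C=C(O[Si](C(C)C)(C(C)C)C(C)C)C(CC=C(C)C)=C1OC | intermediate
18 | methyl (3R)-3-[2-hydroxy-6-methoxy-5-(3-methylbut-2-enyl)-4-(triisopropylsilyloxy)phenyl]hexanoate | CCC[C@H](CC(=O)OC)c1c(O)cc(O[Si](C(C)C)(C(C)C)C(C)C)c(CC=C(C)C)c1OC | intermediate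
19 | methyl (3R)-3-[2-hydroxy-3-(hydroxymethyl)-6-methoxy-5-(3-methylbut-2-enyl)-4-(triisopropylsilyloxy)phenyl]hexanoate | CCC[C@H](CC(=O)OC)c1c(O)c(CO)c(O[Si](C(C)C)(C(C)C)C(C)C)c(CC=C(C)C)c1OC | intermediate
20 | methyl (3R)-3-[3-formyl-2-hydroxy-6-methoxy-5-(3-methylbut-2-enyl)-4-(triisopropylsilyloxy)phenyl]hexanoate | CCC[C@H](CC(=O)OC)c1c(O)c(C=O)c(O[Si](C(C)C)(C(C)C)C(C)C)c(CC=C(C)C)c1OC | intermediate
21 | (4R)-5-methoxy-6-(3-methylbut-2-enyl)-2-oxo-4-propyl-7-(triisopropylsilyloxy)chromane-8-carbaldehyde | CCC[C@@H]1CC(=O)Oc2c1c(OC)c(CC=C(C)C)c(O[Si](C(C)C)(C(C)C)C(C)C)c2C=O | intermediate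
22 | (4R)-7-hydroxy-5-methoxy-6-(3-methylbut-2-enyl)-2-oxo-4-propylchromane-8-carbaldehyde | CCC[C@@H]1CC(=O)Oc2c1c(OC)c(CC=C(C)C)c(O)c2C=O | intermediate
23 | (R)-but-3-en-2-ol | C[C@@H](O)C=C | starting material
24 | (4R)-7-[(2S)-but-3-en-2-yloxy]-5-methoxy-6-(3-methylbut-2-enyl)-2-oxo-4-propylchromane-8-carbaldehyde | CCC[C@@H]1CC(=O)Oc2c1c(OC)c(CC=C(C)C)c(O[C@@H](C)C=C)c2C=O | intermediate
25 | C3 epimer of 26: lactone onto the C5 hydroxyl of (3R)-3-[(2S,3R)-5-hydroxy-7-methoxy-2,3-dimethyl-8-(3-methylbut-2-enyl)-4-oxochroman-6-yl]hexanoic acid (cis-2,3-dimethyl) | CCC[C@@H]1CC(=O)Oc2c1c(OC)c(CC=C(C)C)c1c2C(=O)[C@H](C)[C@H](C)O1 | intermediate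
26 | lactone onto the C5 hydroxyl of (3R)-3-[(2S,3S)-5-hydroxy-7-methoxy-2,3-dimethyl-8-(3-methylbut-2-enyl)-4-oxochroman-6-yl]hexanoic acid (tricyclic dihydrocoumarin–chromanone, trans-2,3-dimethyl) | CCC[C@@H]1CC(=O)Oc2c1c(OC)c(CC=C(C)C)c1c2C(=O)[C@@H](C)[C@H](C)O1 | intermediate
27 | (3R)-3-[(2S,3S)-5-hydroxy-7-methoxy-2,3-dimethyl-8-(3-methylbut-2-enyl)-4-oxochroman-6-yl]hexanoic acid | CCC[C@H](CC(=O)O)c1c(O)c2c(c(CC=C(C)C)c1OC)O[C@@H](C)[C@H](C)C2=O | target

## Step count and least certain steps

Total: 11 steps. Longest linear sequence: 9 steps (1, 3, 5, 6, 7, 8, 9, 10, 11) from anhydride 1.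

**Step 5 (key step).** The most likely failure is a mismatch of rates. The vinylogous ester 9 opens reluctantly, while at the temperature this requires the unhindered ynol ether 13 is lost to oligomerisation or 1,3-silyl shift. The phenol product can also be O-acylated by the vinylketene. The fallback generates vinylketene 14 at room temperature by 1,4-dehydrochlorination instead of ring opening; it sets out from 2 and returns at 18.
- Acid 2 is activated with carbonyldiimidazole and homologated with potassium allyl malonate, MgCl2 and Et3N to 1-allyl 7-methyl (5S)-3-oxo-5-propylheptanedioate F1.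
- K2CO3 and prenyl bromide 4 give the C-prenylated keto ester F2.
- O-methylation of its potassium enolate (KHMDS, DMPU, dimethyl sulfate) gives the β-methoxy enoate F3.
- Pd(PPh3)4 and morpholine remove the allyl group to give the acid F4.
- Oxalyl chloride gives the acid chloride F5. With Et3N and 13 this loses HCl across the γ-position to form 14, which continues by the same cycloaddition, ring opening and closure to 18 on gentle warming.

**Step 4.** The most likely failure is disproportionation of monolithium acetylide before it is oxidised, together with loss of the small, hydrolysis-prone ynol ether on isolation. The fallback uses a substituted ynol ether whose acetylide is stable and which brings the C4 carbon with it; it sets out from 9 and returns at 20.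
- Commercial 3,3-diethoxyprop-1-yne F6 is lithiated, oxidised with lithium tert-butyl peroxide and silylated with TIPSOTf to 3,3-diethoxy-1-(triisopropylsilyloxy)prop-1-yne F7.
- Benzannulation of 9 with F7 under the conditions of step 5 should give the aryl acetal F8. The substituted alkyne carbon still bonds to the ketene carbon, so the acetal lands on C4a.
- Pyridinium p-toluenesulfonate in wet acetone unmasks aldehyde 20, so steps 4 to 6 are bypassed.

**Step 10.** Several processes may interfere: slow formation of the acyl anion equivalent at an electron-rich aldehyde substituted at both ortho positions, acyl transfer from the aryl lactone to carbene or DBU, erosion of C2 by enolate β-elimination and re-addition, and incomplete equilibration at C3. The fallback is a thiol-catalysed radical-chain hydroacylation from 24 to 26 (tert-dodecanethiol, azobisisobutyronitrile, toluene, 80 °C). The acyl radical closes 6-exo onto the butenyl alkene and the primary radical is reduced by the thiol. Et3N at room temperature then equilibrates 25 to 26. No compound outside the list is made (F0).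

**Step 9.** The hindered, hydrogen-bonded phenol may be slow in SN2 at a secondary allylic carbon, so that SN2' attack, elimination of the activated alcohol or partial loss of configurational purity compete. The fallback is a palladium-catalysed asymmetric allylic etherification (Tsuji–Trost type) of 22 to 24. It uses (E)-but-2-enyl methyl carbonate, Pd2(dba)3·CHCl3 (zerovalent palladium) and the enantiomer of N,N'-(cyclohexane-1,2-diyl)bis[2-(diphenylphosphino)benzamide] that delivers the branched (S)-ether, in CH2Cl2 at rt. The stereocentre is then set by the catalyst and not by inversion. No compound outside the list is made (F0).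

**Step 3.** Amine-promoted dimerisation of aldoketene 8 may outrun cycloaddition with the internal ynol ether. Interchange of the ester and acid chloride termini through a cyclic acyloxonium ion would erode the enantiomeric purity. The fallback generates the ketene without amine; it sets out from 7 and returns at 9. α-Bromination of 7 (N-bromosuccinimide, trace HBr) gives methyl (3R)-3-(1-bromo-2-chloro-2-oxoethyl)hexanoate F9. Activated zinc in Et2O/DME in the presence of 6 then releases 8 by dehalogenation for the same [2+2] cycloaddition.

## Further compounds

F1 | step 5 | 1-allyl 7-methyl (5S)-3-oxo-5-propylheptanedioate | CCC[C@H](CC(=O)OC)CC(=O)CC(=O)OCC=C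
F2 | step 5 | 1-allyl 7-methyl (5S)-2-(3-methylbut-2-enyl)-3-oxo-5-propylheptanedioate, both configurations at C2 | CCC[C@H](CC(=O)OC)CC(=O)C(CC=C(C)C)C(=O)OCC=C
F3 | step 5 | 1-allyl 7-methyl (5S)-3-methoxy-2-(3-methylbut-2-enyl)-5-propylhept-2-enedioate, alkene geometry not fixed | CCC[C@H](CC(=O)OC)CC(OC)=C(CC=C(C)C)C(=O)OCC=C
F4 | step 5 | (5S)-3-methoxy-5-(2-methoxy-2-oxoethyl)-2-(3-methylbut-2-enyl)oct-2-enoic acid | CCC[C@H](CC(=O)OC)CC(OC)=C(CC=C(C)C)C(=O)O
F5 | step 5 | methyl (3S)-3-[4-chloro-2-methoxy-3-(3-methylbut-2-enyl)-4-oxobut-2-enyl]hexanoate | CCC[C@H](CC(=O)OC)CC(OC)=C(CC=C(C)C)C(=O)Cl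
F6 | step 4 | 3,3-diethoxyprop-1-yne | CCOC(OCC)C#C
F7 | step 4 | 3,3-diethoxy-1-(triisopropylsilyloxy)prop-1-yne | CCOC(OCC)C#CO[Si](C(C)C)(C(C)C)C(C)C
F8 | step 4 | methyl (3R)-3-[3-(diethoxymethyl)-2-hydroxy-6-methoxy-5-(3-methylbut-2-enyl)-4-(triisopropylsilyloxy)phenyl]hexanoate | CCC[C@H](CC(=O)OC)c1c(O)c(C(OCC)OCC)c(O[Si](C(C)C)(C(C)C)C(C)C)c(CC=C(C)C)c1OC
F0 | step 10 | none | none
F0 | step 9 | none | none
F9 | step 3 | methyl (3R)-3-(1-bromo-2-chloro-2-oxoethyl)hexanoate, both configurations at the CHBr carbon | CCC[C@H](CC(=O)OC)C(Br)C(=O)Cl
A1 | alternative 1 | (4R)-5-methoxy-6-(3-methylbut-2-enyl)-2-oxo-4-propyl-8-(trimethylsilyl)chroman-7-yl trifluoromethanesulfonate | CCC[C@@H]1CC(=O)Oc2c1c(OC)c(CC=C(C)C)c(OS(=O)(=O)C(F)(F)F)c2[Si](C)(C)C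
A2 | alternative 1 | (2S,3R)-3-(4-methoxybenzyloxy)-2-methylbutanoic acid | OC(=O)[C@@H](C)[C@@H](C)OCc1ccc(OC)cc1
A3 | alternative 1 | (4R)-7-hydroxy-5-methoxy-8-[(2S,3R)-3-(4-methoxybenzyloxy)-2-methylbutanoyl]-6-(3-methylbut-2-enyl)-4-propylchroman-2-one | CCC[C@@H]1CC(=O)Oc2c1c(OC)c(CC=C(C)C)c(O)c2C(=O)[C@@H](C)[C@@H](C)OCc1ccc(OC)cc1
A4 | alternative 2 | (4R)-7-[(2S)-but-3-en-2-yloxy]-5-methoxy-6-(3-methylbut-2-enyl)-2-oxo-4-propylchromane-8-carbaldehyde | CCC[C@@H]1CC(=O)Oc2c1c(OC)c(CC=C(C)C)c(O[C@@H](C)C=C)c2C=O
A5 | alternative 2 | lactone onto the C5 hydroxyl of (3R)-3-[(2S,3S)-5-hydroxy-7-methoxy-2,3-dimethyl-8-(3-methylbut-2-enyl)-4-oxochroman-6-yl]hexanoic acid | CCC[C@@H]1CC(=O)Oc2c1c(OC)c(CC=C(C)C)c1c2C(=O)[C@@H](C)[C@H](C)O1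
A6 | alternative 3 | methyl (3R)-3-[7-methoxy-5-(methoxymethoxy)-8-(3-methylbut-2-enyl)-4-oxo-4H-chromen-6-yl]hexanoate | CCC[C@H](CC(=O)OC)c1c(OCOC)c2c(c(CC=C(C)C)c1OC)OC=CC2=O
A7 | alternative 3 | methyl (3R)-3-[(2S,3S)-7-methoxy-5-(methoxymethoxy)-2,3-dimethyl-8-(3-methylbut-2-enyl)-4-oxochroman-6-yl]hexanoate | CCC[C@H](CC(=O)OC)c1c(OCOC)c2c(c(CC=C(C)C)c1OC)O[C@@H](C)[C@H](C)C2=O
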